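The ratio of the two charges, 2.00, hardly shows at the top of the curves: the winter flask reads 59.9 % of target at 1.33 min, and the summer run reads 59.5 % at 2.00 min.

| flask | substrate | remark | time |
|---|---|---|---|
| winter | 0.50 M | the very flask that is asked about, followed so far |  |
| summer | 0.25 M | run made earlier |  |
| flask | 0.50 M |  | 1.5 h |

| run | time / min | target / % | substrate / % |
|---|---|---|---|
| winter | 0.417 | 42.2 | 9.2 |
| winter | 1.33 | 59.9 | 0 |
| winter | 5.00 | 52.9 | 0 |
| winter | 15.0 | 30.2 | 0.4 |
| winter | 50.0 | 11.4 | 0 |
| summer | 0.667 | 53.3 | 1.7 |
| summer | 2.00 | 59.5 | 0.7 |
| summer | 6.00 | 49.6 | 0.2 |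
| summer | 20.0 | 23.2 | 0.6 |
| summer | 60.0 | 10.5 | 0 |

(standard deviation of a reading: 0.5 percentage points)

1. time up to 1.5 h at which target stands highest, in min
2. the amount of target, in percent of the substrate charged, at that time

The winter readings hold an apparent contradiction. Between 0.417 min and 1.33 min, substrate falls by 9.2 percentage points, yet target gains 18 points. The excess must come from material that is read as neither substrate nor target. This unaccounted share, the mass-balance gap, is 48.6 % at 0.417 min and falls to 40.1 % at 1.33 min. By 5.00 min it has risen to 47.1 %, so it passes through a minimum in between. Once substrate reads 0 %, that minimum is the top of target. The summer run, at 0.25 M of substrate, reads a nearly equal share of 39.8 % at 2.00 min. Taking the summer curve as a stand-in for the winter one and freezing the share at its winter reading, which carries a scatter of 0.5 points, my own reckoning puts the top of the winter flask near 59.9 %, somewhere between 1.33 min and 2.00 min; that height is the winter reading restated, not an independent value.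

The forecast reads the same lag, “suggesting a short-lived intermediate”, and gives 60.3 % (59.3 % to 61.8 %) at 1.5 min (1 min to 2.2 min).

The winter flask reaches 60.0 % of target at 1.68 min.

    substrate → intermediate (k = 0.0970 s⁻¹)
    intermediate ⇌ target (K = 13.0, k = 0.0580 s⁻¹)
    intermediate ⇌ isomer of the product A (K = 3.10, k = 0.0350 s⁻¹)
    target ⇌ isomer of the product B (K = 6.70, k = 0.00140 s⁻¹)
    target → over-reaction product (k = 1.80 × 10⁻⁴ s⁻¹)

At that time the unaccounted share is 40.0 %, and isomer of the product A holds 26.3 % of the charge. Applied to the neighbouring flask with [substrate] of 0.20 M, the frozen share leaves 0.120 M of target at the top, which is 59.9 % of its charge, and that flask reaches 60.0 %.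

Readings and results were generated by integration with made-up constants, noise included.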